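## Retrosynthetic overview

1. Target ⇒ dienyl bis(triflate): one hydrogenation cuts both C–OTf and both O-benzyl bonds and saturates the diene, so C10–H is delivered last, from the convex face ⇒ 10-alkyl tetracyclic enedione.
2. Key disconnection C10–C1′ (ring to chain): a chain nitronate (nucleophilic form of a carbon that is an electrophile in its bromide) adds to the meso ladder enedione, then HNO2 is lost. The chiral catalyst picks one of the two enantiotopic olefinic carbons and so fixes the absolute configuration of the whole molecule.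
3. meso Enedione ⇒ [2+2] photocycloaddition of bicyclo[2.2.0]hex-2-ene with 2,5-dibromo-1,4-benzoquinone, then Zn.
4. Bicyclohexene ⇒ Ramberg–Bäcklund contraction of a cyclobutane-fused thiolane made from cis-cyclobutane-1,2-dicarboxylic anhydride; nitro chain ⇒ 1,3-di-O-benzylglycerol + 1,8-dibromooctane + AgNO2.
5. Ring order: ring C (outer cyclobutane, bought) → ring B (Ramberg–Bäcklund) → ring A (photocycloaddition), which arrives already fused to ring D (six-membered, from the quinone).

Locants: tetracyclo[6.4.0.0(2,7).0(3,6)]dodecane; C1/C8 are the ring A–ring D fusion, C9–C12 the other ring D carbons, C10 carries the chain. "Ladder core" means all four ring fusions cis and neighbouring rings anti. R = 8-[1,3-bis(benzyloxy)propan-2-yloxy]octyl.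

Assumption: 1, 9, 12 and 13 are bought as such.
Assumption: one enantiomer of the thiourea in step 9 is taken to select the olefinic carbon shown; which enantiomer does so is to be established on the first run.

## Route

Step 1
Reactants: 1 cis-cyclobutane-1,2-dicarboxylic anhydride
Product: 2 cis-cyclobutane-1,2-diyldimethanol
Conditions: LiAlH4, THF, 0 °C → reflux; H2O/NaOH work-up
Reagents that add atoms: none
Why: LiAlH4 reduction of the cyclic anhydride to the diol leaves the cis ring stereocentres untouched.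

Step 2
Reactants: 2 cis-cyclobutane-1,2-diyldimethanol
Product: 3 cis-cyclobutane-1,2-diylbis(methylene) dimethanesulfonate
Conditions: MsCl, Et3N, CH2Cl2, 0 °C
Reagents that add atoms: methanesulfonyl chloride CS(=O)(=O)Cl
Why: Mesylation turns both primary alcohols into leaving groups without touching the ring.

Step 3
Reactants: 3 cis-cyclobutane-1,2-diylbis(methylene) dimethanesulfonate
Product: 4 cis-3-thiabicyclo[3.2.0]heptane
Conditions: Na2S·9H2O, DMF, 80 °C
Reagents that add atoms: sodium sulfide [Na+].[Na+].[S-2]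
Why: Double SN2 displacement by sulfide closes the thiolane (thioether cyclisation) and carries the cis fusion over.

Step 4
Reactants: 4 cis-3-thiabicyclo[3.2.0]heptane
Product: 6 2-chloro-cis-3-thiabicyclo[3.2.0]heptane 3,3-dioxide, via alpha-chloro sulfide 5 (not isolated)
Conditions: NCS, CH2Cl2, 0 °C → rt; then mCPBA, 0 °C → rt
Reagents that add atoms: N-chlorosuccinimide O=C1CCC(=O)N1Cl; 3-chloroperoxybenzoic acid OOC(=O)c1cccc(Cl)c1
Why: Alpha-chlorination of the sulfide through the chlorosulfonium ylide (Pummerer-type) followed by peracid S-oxidation gives the alpha-chloro sulfone, whose C–Cl centre is lost in step 5 and so need not be controlled.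

Step 5
Reactants: 6 2-chloro-cis-3-thiabicyclo[3.2.0]heptane 3,3-dioxide
Product: 8 cis-bicyclo[2.2.0]hex-2-ene, via episulfone 7 (not isolated)
Conditions: t-BuOK, DMSO, 25 °C; product distilled at reduced pressure into a −78 °C trap
Reagents that add atoms: none
Why: Ramberg–Bäcklund reaction, in which the alpha-prime sulfonyl carbanion displaces chloride to the episulfone and SO2 extrusion forms the cyclobutene of ring B, the cis fusion being the only one the ring allows.

Step 6
Reactants: 8 cis-bicyclo[2.2.0]hex-2-ene (1.5 equiv); 9 2,5-dibromo-1,4-benzoquinone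
Product: 11 meso-(1S,2R,3S,6R,7S,8R)-tetracyclo[6.4.0.0(2,7).0(3,6)]dodec-10-ene-9,12-dione, via dibromo photoadduct 10 (not isolated)
Conditions: hν (blue LEDs), CH2Cl2, 0 °C; then Zn dust (2.2 equiv), AcOH, 0 °C, 30 min
Reagents that add atoms: none
Why: Enone-type [2+2] photocycloaddition of the brominated quinone C=C (which reacts at carbon instead of giving the oxetane) on the exo face of 8, with ring D turned away from ring B, sets the cis,anti,cis,anti,cis ladder, and Zn/AcOH reductive debromination of the alpha-bromo ketone and the bromo-enedione returns the meso enedione with the cis fusion re-set by convex-face protonation.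

Step 7
Reactants: 12 1,3-bis(benzyloxy)propan-2-ol; 13 1,8-dibromooctane (4 equiv)
Product: 14 2-[(8-bromooctyl)oxy]-1,3-bis(benzyloxy)propane
Conditions: NaH, Bu4NI (cat.), THF–DMF, 0 → 40 °C
Reagents that add atoms: none
Why: Williamson ether synthesis, with the excess of dibromide suppressing double etherification.

Step 8
Reactants: 14 2-[(8-bromooctyl)oxy]-1,3-bis(benzyloxy)propane
Product: 15 2-[(8-nitrooctyl)oxy]-1,3-bis(benzyloxy)propane
Conditions: AgNO2, Et2O, 0 °C → rt, dark, 48 h
Reagents that add atoms: silver nitrite [Ag+].[O-]N=O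
Why: Victor Meyer nitrite displacement (AgNO2 favours N-alkylation with primary bromides) turns the electrophilic chain terminus into a nitroalkane, the nucleophilic partner for step 9.

Step 9
Reactants: 11 meso-tetracyclo[6.4.0.0(2,7).0(3,6)]dodec-10-ene-9,12-dione; 15 2-[(8-nitrooctyl)oxy]-1,3-bis(benzyloxy)propane (1.1 equiv)
Product: 18 (1S,2R,3S,6R,7S,8R)-10-R-tetracyclo[6.4.0.0(2,7).0(3,6)]dodec-10-ene-9,12-dione, via nitro Michael adduct 16 (not isolated), via exocyclic alkylidene dione 17 (not isolated)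
Conditions: 1-[3,5-bis(trifluoromethyl)phenyl]-3-[trans-2-(dimethylamino)cyclohexyl]thiourea (10 mol %; catalyst enantiomer chosen for the required configuration of 18), PhMe, 0 °C, 72 h; then Et3N (1.5 equiv), 0 °C → rt, quench into pH 7 buffer as soon as 16 and 17 are consumed
Reagents that add atoms: none
Why: Proposed new method: the tertiary amine of the thiourea deprotonates 15 while the thiourea hydrogen-bonds one of the two enantiotopic carbonyls of meso 11, so the nitronate (a reversed-polarity chain carbon, electrophilic in bromide 14) adds on the convex face to only one olefinic carbon, and E1cB loss of nitrite from 16 followed by tautomerisation of 17 into the ring leaves the chain on C10 with no stereocentre there yet, so that which olefinic carbon carries the chain records the enantioselection; the closest known reaction type is the aminourea-catalysed desymmetrising nitroalkane Michael addition/HNO2 elimination (formal vinylic C–H alkylation) of prochiral cyclopentene-1,3-diones.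

Step 10
Reactants: 18 (1S,2R,3S,6R,7S,8R)-10-R-tetracyclo[6.4.0.0(2,7).0(3,6)]dodec-10-ene-9,12-dione
Product: 22 (1S,2R,3S,6R,7S,8R)-10-R-tetracyclo[6.4.0.0(2,7).0(3,6)]dodeca-9,11-diene-9,12-diyl bis(trifluoromethanesulfonate), via lithium enolate 19 (not isolated), via keto enol triflate 20 (not isolated), via potassium dienolate 21 (not isolated)
Conditions: LiBH(s-Bu)3 (1.05 equiv), THF, −78 °C; PhNTf2 (1.1 equiv), −78 → −20 °C; KN(SiMe3)2 (1.3 equiv), −78 °C; PhNTf2 (1.3 equiv), −78 → 0 °C; cold work-up, used at once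
Reagents that add atoms: N-phenylbis(trifluoromethanesulfonimide) O=S(=O)(N(c1ccccc1)S(=O)(=O)C(F)(F)F)C(F)(F)F
Why: Conjugate hydride addition to the unsubstituted beta-carbon C11 gives the C9 enolate regiospecifically and O-triflation traps it, after which the remaining ketone is enolised towards the doubly activated C11 methylene and trapped again (conjugate reduction–enolate triflation), with no stereocentre formed and 22 kept at or below 0 °C because it is a bicyclo[4.2.0]octa-2,4-diene that can ring-open electrocyclically on heating.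

Step 11
Reactants: 22 (1S,2R,3S,6R,7S,8R)-10-R-tetracyclo[6.4.0.0(2,7).0(3,6)]dodeca-9,11-diene-9,12-diyl bis(trifluoromethanesulfonate)
Product: 23 2-({8-[(1R,2S,3S,6R,7R,8S,10S)-tetracyclo[6.4.0.0(2,7).0(3,6)]dodecan-10-yl]octyl}oxy)propane-1,3-diol
Conditions: H2 (5 atm), Pd(OH)2/C, NaHCO3, EtOAc–EtOH, 0 °C → rt
Reagents that add atoms: none
Why: Hydrogenolysis of both enol triflates to C–H (the known enol-triflate route from ketone to methylene), syn hydrogenation of the resulting diene from the convex face of ring D (the face opposite ring A, where the ring-fusion hydrogens sit), which places H on C10 cis to those hydrogens and so sets (10S), and benzyl ether hydrogenolysis all run on the same catalyst.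

## Compound list

1 | cis-cyclobutane-1,2-dicarboxylic anhydride (meso) | O=C1OC(=O)[C@@H]2CC[C@H]12 | starting material
2 | cis-cyclobutane-1,2-diyldimethanol (meso) | OC[C@@H]1CC[C@@H]1CO | intermediate
3 | cis-cyclobutane-1,2-diylbis(methylene) dimethanesulfonate (meso) | CS(=O)(=O)OC[C@@H]1CC[C@@H]1COS(C)(=O)=O | intermediate
4 | cis-3-thiabicyclo[3.2.0]heptane (meso) | C1SC[C@@H]2CC[C@H]12 | intermediate
5 | 2-chloro-cis-3-thiabicyclo[3.2.0]heptane (racemic, both C2 epimers; one enantiomer drawn) | ClC1SC[C@@H]2CC[C@H]12 | intermediate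
6 | 2-chloro-cis-3-thiabicyclo[3.2.0]heptane 3,3-dioxide (racemic, both C2 epimers; one enantiomer drawn) | ClC1S(=O)(=O)C[C@@H]2CC[C@H]12 | intermediate
7 | 3-thiatricyclo[3.2.0.0(2,4)]heptane 3,3-dioxide (episulfone, cis cyclobutane fusion) | O=S1(=O)C2C1[C@H]1CC[C@@H]21 | intermediate
8 | cis-bicyclo[2.2.0]hex-2-ene | C1=C[C@H]2CC[C@@H]12 | intermediate
9 | 2,5-dibromo-1,4-benzoquinone | O=C1C=C(Br)C(=O)C=C1Br | starting material
10 | rac-1,10-dibromotetracyclo[6.4.0.0(2,7).0(3,6)]dodec-10-ene-9,12-dione (ladder core, Br on one ring A–D fusion carbon and on the olefinic carbon para to it; one enantiomer drawn) | C1=C(Br)C(=O)[C@@H]2[C@](Br)(C1=O)[C@H]1[C@@H]3CC[C@@H]3[C@@H]21 | intermediate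
11 | meso-(1S,2R,3S,6R,7S,8R)-tetracyclo[6.4.0.0(2,7).0(3,6)]dodec-10-ene-9,12-dione (ladder core) | C1=CC(=O)[C@@H]2[C@H](C1=O)[C@H]1[C@@H]3CC[C@@H]3[C@@H]21 | intermediate
12 | 1,3-bis(benzyloxy)propan-2-ol | OC(COCc1ccccc1)COCc1ccccc1 | starting material
13 | 1,8-dibromooctane | BrCCCCCCCCBr | starting material
14 | 2-[(8-bromooctyl)oxy]-1,3-bis(benzyloxy)propane | BrCCCCCCCCOC(COCc1ccccc1)COCc1ccccc1 | intermediate
15 | 2-[(8-nitrooctyl)oxy]-1,3-bis(benzyloxy)propane | [O-][N+](=O)CCCCCCCCOC(COCc1ccccc1)COCc1ccccc1 | intermediate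
16 | (1S,2R,3S,6R,7S,8R)-10-{8-[1,3-bis(benzyloxy)propan-2-yloxy]-1-nitrooctyl}tetracyclo[6.4.0.0(2,7).0(3,6)]dodecane-9,12-dione (mixture at C10 and C1′) | [O-][N+](=O)C(CCCCCCCOC(COCc1ccccc1)COCc1ccccc1)C1CC(=O)[C@@H]2[C@H](C1=O)[C@H]1[C@@H]3CC[C@@H]3[C@@H]21 | intermediate
17 | (1S,2R,3S,6R,7S,8R)-10-{8-[1,3-bis(benzyloxy)propan-2-yloxy]octylidene}tetracyclo[6.4.0.0(2,7).0(3,6)]dodecane-9,12-dione (E/Z mixture) | c1ccccc1COCC(COCc1ccccc1)OCCCCCCCC=C1CC(=O)[C@@H]2[C@H](C1=O)[C@H]1[C@@H]3CC[C@@H]3[C@@H]21 | intermediate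
18 | (1S,2R,3S,6R,7S,8R)-10-R-tetracyclo[6.4.0.0(2,7).0(3,6)]dodec-10-ene-9,12-dione | c1ccccc1COCC(COCc1ccccc1)OCCCCCCCCC1=CC(=O)[C@@H]2[C@H](C1=O)[C@H]1[C@@H]3CC[C@@H]3[C@@H]21 | intermediate
19 | lithium (1S,2R,3S,6R,7S,8R)-10-R-12-oxotetracyclo[6.4.0.0(2,7).0(3,6)]dodec-9-en-9-olate | [Li+].c1ccccc1COCC(COCc1ccccc1)OCCCCCCCCC1CC(=O)[C@@H]2[C@H](C=1[O-])[C@H]1[C@@H]3CC[C@@H]3[C@@H]21 | intermediate
20 | (1S,2R,3S,6R,7S,8R)-10-R-12-oxotetracyclo[6.4.0.0(2,7).0(3,6)]dodec-9-en-9-yl trifluoromethanesulfonate | c1ccccc1COCC(COCc1ccccc1)OCCCCCCCCC1CC(=O)[C@@H]2[C@H](C=1OS(=O)(=O)C(F)(F)F)[C@H]1[C@@H]3CC[C@@H]3[C@@H]21 | intermediate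
21 | potassium (1S,2R,3S,6R,7S,8R)-10-R-9-(trifluoromethanesulfonyloxy)tetracyclo[6.4.0.0(2,7).0(3,6)]dodeca-9,11-dien-12-olate | [K+].c1ccccc1COCC(COCc1ccccc1)OCCCCCCCCC1C=C([O-])[C@@H]2[C@H](C=1OS(=O)(=O)C(F)(F)F)[C@H]1[C@@H]3CC[C@@H]3[C@@H]21 | intermediate
22 | (1S,2R,3S,6R,7S,8R)-10-R-tetracyclo[6.4.0.0(2,7).0(3,6)]dodeca-9,11-diene-9,12-diyl bis(trifluoromethanesulfonate) | c1ccccc1COCC(COCc1ccccc1)OCCCCCCCCC1C=C(OS(=O)(=O)C(F)(F)F)[C@@H]2[C@H](C=1OS(=O)(=O)C(F)(F)F)[C@H]1[C@@H]3CC[C@@H]3[C@@H]21 | intermediate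
23 | 2-({8-[(1R,2S,3S,6R,7R,8S,10S)-tetracyclo[6.4.0.0(2,7).0(3,6)]dodecan-10-yl]octyl}oxy)propane-1,3-diol (ladder core; chain on C10 on the ring D face that carries ring A) | OCC(CO)OCCCCCCCC[C@H]1CC[C@@H]2[C@H](C1)[C@H]1[C@@H]3CC[C@@H]3[C@@H]21 | target

## Step count and risks

Total steps: 11. Longest linear sequence: 9 (steps 1–6, then 9–11); steps 7–8 make the chain separately.

**Step 9 (most likely to fail).** Risks: poor discrimination between the two olefinic carbons, retro-Michael erosion before nitrite is lost, a second addition to 18, or base-promoted tautomerisation of 11 or 18 to a cyclobutene-fused hydroquinone. The fallback moves the enantio-determining event to a carbonyl but keeps the nitronate C–C bond. It sets out from 11: Corey–Bakshi–Shibata mono-reduction ((S)-1-methyl-3,3-diphenyltetrahydro-1H,3H-pyrrolo[1,2-c][1,3,2]oxazaborole or its enantiomer, whichever reduces the C9 carbonyl, BH3·SMe2, THF, −40 °C) gives the hydroxy enone F1. Its single enone accepts the nitronate of 15 only at C10 (DBU cat., MeCN, 0 °C) to give the nitro hydroxy ketone F2. Dess–Martin oxidation of F2 comes back to the route at 16, which loses HNO2 with Et3N and goes on to 18 as in step 9.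

**Step 10.** Risks: 1,2-reduction instead of conjugate reduction, enolisation towards a ring-fusion carbon, or loss of 22 on handling. The fallback uses no enol triflates and removes both oxygens as thioketals. It sets out from 18: H2, Pd(OH)2/C, EtOAc–EtOH saturates the enedione C=C from the convex face and removes both benzyl groups to give the saturated dione diol F3. Ethane-1,2-dithiol, BF3·OEt2, CH2Cl2, 0 °C gives the bis(dithiolane) F4. Raney nickel (Ni) in EtOH at room temperature desulfurises F4 and comes back to the route at 23. C10 is alpha to a ketone in F3, so the thioketalisation is kept cold and short to avoid epimerisation.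

**Step 11.** Risks: incomplete C–O hydrogenolysis, palladium-mediated dehydrogenation of the diene to an arene, or modest facial selectivity at C10. The fallback removes the second oxygen through a hydrazone and never forms a diene. It sets out from 20, isolated by stopping step 10 after the first triflation: Pd(OAc)2, PPh3, HCO2H, Et3N, DMF, 40 °C gives the beta,gamma-unsaturated ketone F5. H2, Pd/C, EtOH hydrogenates its C9=C10 bond from the convex face and cleaves the benzyl ethers to give the keto diol F6, in which C10 is beta to the ketone and cannot epimerise. N2H4·H2O, EtOH, 70 °C gives the hydrazone F7, and KOt-Bu, DMSO, room temperature (low-temperature Wolff–Kishner, chosen because the ladder does not survive 200 °C) comes back to the route at 23.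

## Further compounds

F1 | step 9 | hydroxy enone: 11 with the C9 carbonyl reduced to the alcohol, OH on the concave face (ladder core unchanged) | C1=CC(=O)[C@@H]2[C@H]([C@H]1O)[C@H]1[C@@H]3CC[C@@H]3[C@@H]21
F2 | step 9 | nitro hydroxy ketone: F1 carrying the 8-[1,3-bis(benzyloxy)propan-2-yloxy]-1-nitrooctyl group on C10 (mixture at C10 and C1′) | [O-][N+](=O)C(CCCCCCCOC(COCc1ccccc1)COCc1ccccc1)C1CC(=O)[C@@H]2[C@H]([C@H]1O)[C@H]1[C@@H]3CC[C@@H]3[C@@H]21
F3 | step 10 | saturated dione diol: (10S)-10-[8-(1,3-dihydroxypropan-2-yloxy)octyl]tetracyclo[6.4.0.0(2,7).0(3,6)]dodecane-9,12-dione (ladder core, C10–H cis to the ring-fusion hydrogens) | OCC(CO)OCCCCCCCC[C@H]1CC(=O)[C@@H]2[C@H](C1=O)[C@H]1[C@@H]3CC[C@@H]3[C@@H]21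
F4 | step 10 | bis(dithiolane): F3 with both ketones as 1,3-dithiolanes | OCC(CO)OCCCCCCCC[C@H]1CC4(SCCS4)[C@@H]2[C@H](C15SCCS5)[C@H]1[C@@H]3CC[C@@H]3[C@@H]21
F5 | step 11 | beta,gamma-unsaturated ketone: 10-R-tetracyclo[6.4.0.0(2,7).0(3,6)]dodec-9-en-12-one (ladder core) | c1ccccc1COCC(COCc1ccccc1)OCCCCCCCCC1CC(=O)[C@@H]2[C@H](C=1)[C@H]1[C@@H]3CC[C@@H]3[C@@H]21
F6 | step 11 | keto diol: (10R)-10-[8-(1,3-dihydroxypropan-2-yloxy)octyl]tetracyclo[6.4.0.0(2,7).0(3,6)]dodecan-12-one (ladder core, C10–H cis to the ring-fusion hydrogens) | OCC(CO)OCCCCCCCC[C@H]1CC(=O)[C@@H]2[C@H](C1)[C@H]1[C@@H]3CC[C@@H]3[C@@H]21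
F7 | step 11 | hydrazone of F6 at C12 | OCC(CO)OCCCCCCCC[C@H]1CC(=NN)[C@@H]2[C@H](C1)[C@H]1[C@@H]3CC[C@@H]3[C@@H]21
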